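**Retrosynthetic overview**

1. The strategy rests on C4 of ring C: a lone carbonyl carbon bonded to C4a of ring A and to the methoxy-bearing C3, which is the α-carbon of the aryl ketone formed by C2 and ring B. C4 is therefore brought in as carbon monoxide.
2. Target 14 comes from hexamethoxyflavone 13 by cleavage of the O5 methyl group. Ring C of 13 is closed last (O1–C2 bond, acid) from diketone 11, whose only latent phenol is the O8a methoxymethyl ether.
3. Diketone 11 comes from iodide 6, carbon monoxide 10 and ketone 9 in one palladium-catalysed carbonylative ketone arylation that forms C4a–C4 and C3–C4.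
4. Iodide 6 comes from 3-hydroxy-4,5-dimethoxybenzaldehyde 1: iodination next to the hydroxyl, MOM ether, Baeyer–Villiger oxidation with methanolysis, methylation. Ketone 9 comes from Friedel–Crafts acylation of 1,3-dimethoxybenzene 7 with methoxyacetyl chloride 8.
5. Rings A and B are bought preformed; ring C is the only ring made (step 7).

Key step: step 6

Assumption: iodination of 1 is taken to go to C2, between hydroxyl and formyl, as halogenation of 3-hydroxy-4-methoxybenzaldehyde does; the structure of 2 is to be confirmed by NOE/HMBC before it is carried on.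

**Route**

Step 1
Reactants: 1 3-hydroxy-4,5-dimethoxybenzaldehyde
Product: 2 3-hydroxy-2-iodo-4,5-dimethoxybenzaldehyde
Conditions: ICl (1.05 equiv), pyridine, 1,4-dioxane, 0 °C to rt
Reagents that add atoms: iodine monochloride, ClI
Why: Electrophilic aromatic iodination in which the free phenol directs ortho and C2 is also para to the C5 methoxy group, so iodine should enter between hydroxyl and formyl as it does in the halogenation of 3-hydroxy-4-methoxybenzaldehyde.

Step 2
Reactants: 2 3-hydroxy-2-iodo-4,5-dimethoxybenzaldehyde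
Product: 3 2-iodo-4,5-dimethoxy-3-(methoxymethoxy)benzaldehyde
Conditions: MOMCl, i-Pr2NEt, CH2Cl2, 0 °C to rt
Reagents that add atoms: chloromethyl methyl ether, COCCl
Why: O-alkylation of the phenol with an α-chloro ether (Williamson-type acetal formation), which masks the future O1 as an acid-labile group that is stable to peracid, base and palladium.

Step 3
Reactants: 3 2-iodo-4,5-dimethoxy-3-(methoxymethoxy)benzaldehyde
Product: 5 2-iodo-4,5-dimethoxy-3-(methoxymethoxy)phenol, via aryl formate 4 (not isolated)
Conditions: mCPBA, CH2Cl2, 0 °C to rt; then K2CO3 (cat.), MeOH, rt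
Reagents that add atoms: meta-chloroperoxybenzoic acid (mCPBA), OOC(=O)c1cccc(Cl)c1
Why: Baeyer–Villiger oxidation of the aldehyde, in which the electron-rich aryl group (para methoxy) migrates in preference to hydrogen to give formate 4 that catalytic K2CO3 in MeOH transesterifies to the phenol, while the peracid without strong acid should leave the aryl iodide and the MOM acetal untouched.

Step 4
Reactants: 5 2-iodo-4,5-dimethoxy-3-(methoxymethoxy)phenol
Product: 6 2-iodo-1,4,5-trimethoxy-3-(methoxymethoxy)benzene
Conditions: MeI, K2CO3, acetone, 50 °C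
Reagents that add atoms: iodomethane, CI
Why: Williamson ether synthesis on the phenoxide, which fixes the future O5 as a methyl ether so that only the MOM-protected oxygen can later become O1.

Step 5
Reactants: 7 1,3-dimethoxybenzene; 8 methoxyacetyl chloride
Product: 9 1-(2,4-dimethoxyphenyl)-2-methoxyethan-1-one
Conditions: AlCl3 (1.1 equiv), CH2Cl2, −10 to 0 °C; ice/dilute HCl quench
Reagents that add atoms: none
Why: Friedel–Crafts acylation at C4 of 1,3-dimethoxybenzene, para to one methoxy group and ortho to the other, with low temperature and near-stoichiometric AlCl3 chosen so that the ortho methoxy group should not be cleaved.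

Step 6
Reactants: 6 2-iodo-1,4,5-trimethoxy-3-(methoxymethoxy)benzene; 9 1-(2,4-dimethoxyphenyl)-2-methoxyethan-1-one; 10 carbon monoxide
Product: 11 1-(2,4-dimethoxyphenyl)-2-methoxy-3-[3,4,6-trimethoxy-2-(methoxymethoxy)phenyl]propane-1,3-dione (racemic, enolizable)
Conditions: Pd(OAc)2 (5 mol %), Xantphos (6 mol %), CO (5 bar), MgCl2 (1.5 equiv), Et3N (3 equiv), 9 (1.5 equiv), 1,4-dioxane, 80 °C; cold dilute HCl work-up
Reagents that add atoms: none
Why: Pd(OAc)2 is reduced in the flask to zerovalent palladium carrying Xantphos, which inserts into the C–I bond of 6, and CO then coordinates and migrates to give an aroylpalladium iodide (divalent palladium) whose acyl carbon is the future C4. The magnesium enolate of 9, formed by soft enolization with MgCl2/Et3N and held as a chelate by the α-methoxy oxygen, displaces iodide, and C–C reductive elimination forms C3–C4 and returns zerovalent palladium, the diketone being held as its magnesium chelate, which guards it against a second acylation. The closest known reaction type is the palladium-catalysed carbonylative α-arylation of aryl alkyl ketones with aryl iodides to 1,3-diketones. No ring closes here, and the C3 carbon becomes a stereocentre that lies between two carbonyls, is formed racemic without control and is erased when ring C is closed in step 7. The selectivity needed is acyl transfer over direct α-arylation and over O-acylation: the two ortho oxygen substituents of 6 slow direct aryl–enolate coupling and favour CO insertion, CO pressure and the wide bite angle of Xantphos keep palladium on the acyl path, and magnesium chelation steers the enolate to react at carbon. The site of the new ketone is fixed by the iodine of 6, so ring A is acylated at C4a only.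

Step 7
Reactants: 11 1-(2,4-dimethoxyphenyl)-2-methoxy-3-[3,4,6-trimethoxy-2-(methoxymethoxy)phenyl]propane-1,3-dione
Product: 13 2-(2,4-dimethoxyphenyl)-3,5,7,8-tetramethoxy-4H-chromen-4-one, via phenol diketone 12 (not isolated)
Conditions: conc. HCl, MeOH, 65 °C
Reagents that add atoms: none
Why: Acid-catalysed cleavage of the methoxymethyl acetal frees the O8a phenol of 12, which adds to the ring B carbonyl (6-exo-trig) and loses water across C2–C3 to close ring C, the classical acid cyclodehydration of o-hydroxyaryl 1,3-diketones to flavones, and since O8a is the only free hydroxyl a single flavone can form.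

Step 8
Reactants: 13 2-(2,4-dimethoxyphenyl)-3,5,7,8-tetramethoxy-4H-chromen-4-one
Product: 14 2-(2,4-dimethoxyphenyl)-5-hydroxy-3,7,8-trimethoxy-4H-chromen-4-one (5-hydroxy-3,7,8,2',4'-pentamethoxyflavone)
Conditions: BCl3 (1.2 equiv, 1 M in CH2Cl2), CH2Cl2, −20 to 0 °C; then H2O
Reagents that add atoms: none
Why: Chelation-controlled Lewis acid ether cleavage, in which BCl3 binds between the C4 carbonyl and the peri O5 in a six-membered boron chelate and chloride removes that methyl group, so that at low temperature and with about one equivalent the C3, C7, C8 and ring B methoxy groups should be kept.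

**Compound list**

1 | 3-hydroxy-4,5-dimethoxybenzaldehyde | COc1cc(C=O)cc(O)c1OC | starting material
2 | 3-hydroxy-2-iodo-4,5-dimethoxybenzaldehyde | COc1cc(C=O)c(I)c(O)c1OC | intermediate
3 | 2-iodo-4,5-dimethoxy-3-(methoxymethoxy)benzaldehyde | COCOc1c(I)c(C=O)cc(OC)c1OC | intermediate
4 | 2-iodo-4,5-dimethoxy-3-(methoxymethoxy)phenyl formate | COCOc1c(I)c(OC=O)cc(OC)c1OC | intermediate (not isolated)
5 | 2-iodo-4,5-dimethoxy-3-(methoxymethoxy)phenol | COCOc1c(I)c(O)cc(OC)c1OC | intermediate
6 | 2-iodo-1,4,5-trimethoxy-3-(methoxymethoxy)benzene | COCOc1c(I)c(OC)cc(OC)c1OC | intermediate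
7 | 1,3-dimethoxybenzene | COc1cccc(OC)c1 | starting material
8 | methoxyacetyl chloride | COCC(=O)Cl | starting material
9 | 1-(2,4-dimethoxyphenyl)-2-methoxyethan-1-one | COCC(=O)c1ccc(OC)cc1OC | intermediate
10 | carbon monoxide | [C-]#[O+] | starting material
11 | 1-(2,4-dimethoxyphenyl)-2-methoxy-3-[3,4,6-trimethoxy-2-(methoxymethoxy)phenyl]propane-1,3-dione (racemic) | COCOc1c(C(=O)C(OC)C(=O)c2ccc(OC)cc2OC)c(OC)cc(OC)c1OC | intermediate
12 | 1-(2,4-dimethoxyphenyl)-3-(2-hydroxy-3,4,6-trimethoxyphenyl)-2-methoxypropane-1,3-dione (racemic) | COc1ccc(C(=O)C(OC)C(=O)c2c(O)c(OC)c(OC)cc2OC)c(OC)c1 | intermediate (not isolated)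
13 | 2-(2,4-dimethoxyphenyl)-3,5,7,8-tetramethoxy-4H-chromen-4-one | COc1ccc(-c2oc3c(OC)c(OC)cc(OC)c3c(=O)c2OC)c(OC)c1 | intermediate
14 | 2-(2,4-dimethoxyphenyl)-5-hydroxy-3,7,8-trimethoxy-4H-chromen-4-one | COc1ccc(-c2oc3c(OC)c(OC)cc(O)c3c(=O)c2OC)c(OC)c1 | target

**Step count**

Total: 8 steps. Longest linear sequence: 7 steps (steps 1, 2, 3, 4, 6, 7, 8); step 5 is the one-step side branch to ketone 9.

**Steps most likely to fail**

Step 6 (carbonylative coupling). With a doubly ortho-substituted, electron-rich iodide, capture of the aroylpalladium species by the enolate may be slow. Hydrodeiodination, O-acylation of the enolate or retro-Claisen cleavage of the product may then take over.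
The fallback sets out from iodide 6 (with ketone 9) and comes back to the route at diketone 11 by an aldol–oxidation sequence that needs no palladium. Iodine–magnesium exchange on 6 with i-PrMgCl·LiCl (THF, −20 °C) should give [3,4,6-trimethoxy-2-(methoxymethoxy)phenyl]magnesium chloride F1, which is formylated with DMF to 3,4,6-trimethoxy-2-(methoxymethoxy)benzaldehyde F2. Ketone 9 is deprotonated with LiN(i-Pr)2 (THF, −78 °C) to lithium (Z)-1-(2,4-dimethoxyphenyl)-2-methoxyethen-1-olate F3, which should add to F2 and give, after NH4Cl quench, 1-(2,4-dimethoxyphenyl)-3-hydroxy-2-methoxy-3-[3,4,6-trimethoxy-2-(methoxymethoxy)phenyl]propan-1-one F4 as a mixture of racemic diastereomers. Dess–Martin periodinane (CH2Cl2, NaHCO3, rt) then oxidises the carbinol to 11; the configuration of F4 is of no consequence.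

Step 1 (iodination). Iodine may enter para to the hydroxyl (C6) instead of ortho, or twice.
The fallback sets out from aldehyde 1 and comes back at iodide 6, placing iodine last by directed ortho-metalation. Aldehyde 1 is protected (MOMCl, i-Pr2NEt, CH2Cl2) as 3,4-dimethoxy-5-(methoxymethoxy)benzaldehyde F5. Baeyer–Villiger oxidation (mCPBA, CH2Cl2) should give 3,4-dimethoxy-5-(methoxymethoxy)phenyl formate F6, which is methanolysed (K2CO3 cat., MeOH) to 3,4-dimethoxy-5-(methoxymethoxy)phenol F7 and methylated (MeI, K2CO3, acetone) to 1,2,5-trimethoxy-3-(methoxymethoxy)benzene F8. n-BuLi/TMEDA (THF, −78 to 0 °C) should remove the proton between the methoxymethoxy group, the stronger director, and its methoxy neighbour to give [3,4,6-trimethoxy-2-(methoxymethoxy)phenyl]lithium F9, and quenching with I2 gives 6.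

Step 8 (selective demethylation). Cleavage may not stop at O5: the C3 methoxy group (five-membered chelate with the carbonyl) or the C7/C8 pair may also be attacked.
The fallback sets out from phenol 5 and comes back at target 14, carrying the C5 oxygen as a benzyl ether so that the last step is a hydrogenolysis. Phenol 5 with BnBr/K2CO3 (DMF, rt) should give 1-(benzyloxy)-2-iodo-4,5-dimethoxy-3-(methoxymethoxy)benzene F10. The carbonylative coupling of step 6 with 9 and 10 (Pd(OAc)2, Xantphos, CO, MgCl2, Et3N, dioxane, 80 °C) then gives 1-[6-(benzyloxy)-3,4-dimethoxy-2-(methoxymethoxy)phenyl]-3-(2,4-dimethoxyphenyl)-2-methoxypropane-1,3-dione F11. HCl in MeOH removes the MOM group to 1-[6-(benzyloxy)-2-hydroxy-3,4-dimethoxyphenyl]-3-(2,4-dimethoxyphenyl)-2-methoxypropane-1,3-dione F12, which closes in the same flask to 5-(benzyloxy)-2-(2,4-dimethoxyphenyl)-3,7,8-trimethoxy-4H-chromen-4-one F13. H2 with Pd/C (palladium on carbon; EtOAc, rt) removes the benzyl group and gives 14 with every methyl ether left in place.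

**Further compounds**

F1 | step 6 | [3,4,6-trimethoxy-2-(methoxymethoxy)phenyl]magnesium chloride | COCOc1c([Mg]Cl)c(OC)cc(OC)c1OC
F2 | step 6 | 3,4,6-trimethoxy-2-(methoxymethoxy)benzaldehyde | COCOc1c(C=O)c(OC)cc(OC)c1OC
F3 | step 6 | lithium (Z)-1-(2,4-dimethoxyphenyl)-2-methoxyethen-1-olate | [Li+].[O-]/C(=C\OC)c1ccc(OC)cc1OC
F4 | step 6 | 1-(2,4-dimethoxyphenyl)-3-hydroxy-2-methoxy-3-[3,4,6-trimethoxy-2-(methoxymethoxy)phenyl]propan-1-one (mixture of racemic diastereomers) | COCOc1c(C(O)C(OC)C(=O)c2ccc(OC)cc2OC)c(OC)cc(OC)c1OC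
F5 | step 1 | 3,4-dimethoxy-5-(methoxymethoxy)benzaldehyde | COCOc1cc(C=O)cc(OC)c1OC
F6 | step 1 | 3,4-dimethoxy-5-(methoxymethoxy)phenyl formate | COCOc1cc(OC=O)cc(OC)c1OC
F7 | step 1 | 3,4-dimethoxy-5-(methoxymethoxy)phenol | COCOc1cc(O)cc(OC)c1OC
F8 | step 1 | 1,2,5-trimethoxy-3-(methoxymethoxy)benzene | COCOc1cc(OC)cc(OC)c1OC
F9 | step 1 | [3,4,6-trimethoxy-2-(methoxymethoxy)phenyl]lithium | COCOc1c([Li])c(OC)cc(OC)c1OC
F10 | step 8 | 1-(benzyloxy)-2-iodo-4,5-dimethoxy-3-(methoxymethoxy)benzene | COCOc1c(I)c(OCc2ccccc2)cc(OC)c1OC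
F11 | step 8 | 1-[6-(benzyloxy)-3,4-dimethoxy-2-(methoxymethoxy)phenyl]-3-(2,4-dimethoxyphenyl)-2-methoxypropane-1,3-dione (racemic) | COCOc1c(C(=O)C(OC)C(=O)c2ccc(OC)cc2OC)c(OCc2ccccc2)cc(OC)c1OC
F12 | step 8 | 1-[6-(benzyloxy)-2-hydroxy-3,4-dimethoxyphenyl]-3-(2,4-dimethoxyphenyl)-2-methoxypropane-1,3-dione (racemic) | COc1ccc(C(=O)C(OC)C(=O)c2c(O)c(OC)c(OC)cc2OCc2ccccc2)c(OC)c1
F13 | step 8 | 5-(benzyloxy)-2-(2,4-dimethoxyphenyl)-3,7,8-trimethoxy-4H-chromen-4-one | COc1ccc(-c2oc3c(OC)c(OC)cc(OCc4ccccc4)c3c(=O)c2OC)c(OC)c1
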